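**Plan**

- The target has no stereocentres. The only stereocentres on the route are the two bridgeheads of a transient cycloadduct, and they vanish on aromatisation.
- Retrosynthesis: after the protecting groups are restored (ring A saligenin as an acetonide, ring B catechol as benzyl ether and benzyl carbonate), the C3a–C4 and C5–C6 bonds of phthalide ring B are cut and a CO2 bridge is put back between C6 and C3a.
- This is possible because ring B is a hexasubstituted benzene. Its C4–C5 edge (methyl carbon, aryloxy carbon) is a 1-aryloxypropyne. Its C6, C7, C7a and C3a, with the lactone carbonyl on C7a, are the diene of a butenolide-fused 2-pyranone polarised at the terminus that becomes C3a.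
- The ynol ether is cut at its O–C(sp) bond to a ring A phenol (from methyl orsellinate) and 1,1-dibromopropene. The pyranone is cut at C4–C4a and O1–C2 to tetronic acid and an activated benzyloxymalonate.
- Forward: ring A is dressed (formylation, reduction, acetonide, O-alkynylation) while the pyranone ring is fused onto tetronic acid. Ring B is then created from the two fragments with the diaryl ether already in place, and two deprotections finish.

Key step: step 9

Assumption: diethyl 2-(benzyloxy)malonate and 1,1-dibromoprop-1-ene are taken as catalogue compounds.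

**Route**

Step 1
Reactants: 1 diethyl 2-(benzyloxy)malonate
Product: 2 2-(benzyloxy)malonic acid
Conditions: KOH (2.5 equiv), EtOH/H2O, rt; then HCl (aq), 0 °C
Reagents that add atoms: potassium hydroxide, [K+].[OH-]
Why: Saponification of both ethyl esters under mild alkaline conditions leaves the benzyl ether untouched, and cold acidification avoids decarboxylation of the malonic acid.

Step 2
Reactants: 2 2-(benzyloxy)malonic acid
Product: 3 bis(2,4,6-trichlorophenyl) 2-(benzyloxy)malonate
Conditions: 2,4,6-trichlorophenol (2.1 equiv), POCl3, 80 °C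
Reagents that add atoms: 2,4,6-trichlorophenol, Oc1c(Cl)cc(Cl)cc1Cl
Why: POCl3-mediated esterification of a malonic acid with an electron-poor phenol is the standard preparation of the activated bis(aryl) malonates used in cyclocondensations, and the alpha-benzyloxy group is not acid-labile under these conditions.

Step 3
Reactants: 3 bis(2,4,6-trichlorophenyl) 2-(benzyloxy)malonate; 4 tetronic acid
Product: 6 3-(benzyloxy)-4-hydroxy-7H-furo[3,4-b]pyran-2,5-dione, via C-acylated tetronic acid 5 (not isolated)
Conditions: PhBr, reflux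
Reagents that add atoms: none
Why: Thermal cyclocondensation of an activated aryl malonate with a cyclic 1,3-dicarbonyl C,O-dinucleophile: C3 of tetronic acid is acylated to give 5, whose enol oxygen then closes the 4-hydroxy-2-pyranone ring on the second aryl ester, as is established for 4-hydroxycoumarin and 4-hydroxy-6-methyl-2-pyranone.

Step 4
Reactants: 6 3-(benzyloxy)-4-hydroxy-7H-furo[3,4-b]pyran-2,5-dione
Product: 7 benzyl 3-(benzyloxy)-2,5-dioxo-5,7-dihydro-2H-furo[3,4-b]pyran-4-yl carbonate
Conditions: CbzCl, Et3N, CH2Cl2, −20 → 0 °C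
Reagents that add atoms: benzyl chloroformate, O=C(Cl)OCc1ccccc1
Why: O-acylation of the acidic 4-hydroxyl of a 4-hydroxy-2-pyranone with a chloroformate and a tertiary amine takes place on the 4-oxygen; the carbonate lowers the electron density of the diene for step 9 and is removed later by hydrogenolysis.

Step 5
Reactants: 8 methyl orsellinate
Product: 9 methyl 3-formyl-2,4-dihydroxy-6-methylbenzoate
Conditions: Cl2CHOMe, TiCl4, CH2Cl2, 0 °C → rt; then HCl (aq)
Reagents that add atoms: dichloromethyl methyl ether, COC(Cl)Cl; water, O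
Why: Rieche formylation: electrophilic substitution ortho to the TiCl4-bound phenol oxygens should favour C3, which lies between the two hydroxyls and para to the ring methyl, over C5 beside the methyl group, and any 5-formyl isomer is removed by crystallisation.

Step 6
Reactants: 9 methyl 3-formyl-2,4-dihydroxy-6-methylbenzoate
Product: 10 methyl 2,4-dihydroxy-3-(hydroxymethyl)-6-methylbenzoate
Conditions: NaBH4, THF/MeOH, 0 °C; then NH4Cl (aq)
Reagents that add atoms: none
Why: Chemoselective borohydride reduction of an aryl aldehyde beside a hindered, hydrogen-bonded methyl benzoate; low temperature and a buffered quench should keep the electron-rich hydroxybenzyl alcohol from ionising to a quinone methide, and 10 is taken on crude.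

Step 7
Reactants: 10 methyl 2,4-dihydroxy-3-(hydroxymethyl)-6-methylbenzoate
Product: 11 methyl 5-hydroxy-2,2,7-trimethyl-4H-1,3-benzodioxine-6-carboxylate
Conditions: Me2C(OMe)2, PPTS (cat.), acetone, rt
Reagents that add atoms: 2,2-dimethoxypropane, COC(C)(C)OC
Why: Acid-catalysed transketalisation of a 2-hydroxybenzyl alcohol to the 2,2-dimethyl-4H-1,3-benzodioxine; under equilibrating conditions the 4-hydroxyl should be engaged, because the 2-hydroxyl keeps its strong hydrogen bond to the ester carbonyl.

Step 8
Reactants: 11 methyl 5-hydroxy-2,2,7-trimethyl-4H-1,3-benzodioxine-6-carboxylate; 12 1,1-dibromoprop-1-ene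
Product: 14 methyl 2,2,7-trimethyl-5-(prop-1-yn-1-yloxy)-4H-1,3-benzodioxine-6-carboxylate, via bromo enol ether 13 (not isolated)
Conditions: CuI (10 mol %), 2,2'-bipyridine (20 mol %), K3PO4, 12 (1.5 equiv), toluene, 110 °C, sealed; then KOtBu, 1,4-dioxane, rt
Reagents that add atoms: none
Why: CuI-catalysed Ullmann-type C–O coupling of a phenol with a 1,1-dibromoalkene occurs at the C–Br bond trans to the methyl group and should give the (Z)-bromo enol ether 13 with bromine anti to the vinylic hydrogen, so KOtBu completes an E2 dehydrobromination to the ynol ether without an organolithium that would attack the ester.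

Step 9
Reactants: 14 methyl 2,2,7-trimethyl-5-(prop-1-yn-1-yloxy)-4H-1,3-benzodioxine-6-carboxylate; 7 benzyl 3-(benzyloxy)-2,5-dioxo-5,7-dihydro-2H-furo[3,4-b]pyran-4-yl carbonate
Product: 16 methyl 5-{[6-(benzyloxy)-7-{[(benzyloxy)carbonyl]oxy}-4-methyl-1-oxo-1,3-dihydro-2-benzofuran-5-yl]oxy}-2,2,7-trimethyl-4H-1,3-benzodioxine-6-carboxylate, via bridged lactone adduct 15 (not isolated)
Conditions: toluene, 110–140 °C, sealed tube, acid-free glassware
Reagents that add atoms: none
Why: Inverse-demand Diels–Alder reaction followed by cycloreversion: the methyl-bearing, nucleophilic alkyne carbon of 14 bonds to C7a of 7 (the pyranone terminus beta to the butenolide carbonyl) and the oxygen-bearing carbon closes onto C3, an asynchronous (4+2) cycloaddition that gives the 2-oxabicyclo[2.2.2]octadienone 15. Retro-(4+2) loss of CO2 from 15 then leaves ring B aromatic, so this one ring is closed by intermolecular cycloaddition with both new bonds (future C3a–C4 and C5–C6) made in the same operation and the tetra-ortho-substituted diaryl ether carried in intact. The closest known reaction type is the cycloaddition of 2-pyranone-5-carboxylates with ynamines and alkoxyalkynes, which gives benzoates after CO2 extrusion. The two bridgehead stereocentres of 15 are fixed only by the bicyclic frame, form as a racemate and disappear on aromatisation, so no stereocontrol is required. The selectivity needed is regiochemical (methyl beside the lactone CH2, aryloxy beside the benzyloxy carbon) and should follow from pairing the polarised ynol ether with the most electrophilic diene terminus, while the carbonate on O4 removes the donation that a 4-alkoxy group would exert. An aryl ynol ether has no O-alkyl hydrogen for retro-ene ketene formation and should therefore tolerate the heating.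

Step 10
Reactants: 16 methyl 5-{[6-(benzyloxy)-7-{[(benzyloxy)carbonyl]oxy}-4-methyl-1-oxo-1,3-dihydro-2-benzofuran-5-yl]oxy}-2,2,7-trimethyl-4H-1,3-benzodioxine-6-carboxylate
Product: 17 methyl 5-[(6,7-dihydroxy-4-methyl-1-oxo-1,3-dihydro-2-benzofuran-5-yl)oxy]-2,2,7-trimethyl-4H-1,3-benzodioxine-6-carboxylate
Conditions: H2 (1 atm), Pd/C (10 %), EtOAc, rt
Reagents that add atoms: none
Why: Catalytic hydrogenolysis cleaves the aryl benzyl ether and the aryl benzyl carbonate (the latter with loss of CO2) much faster than the alkyl-type benzylic C–O bonds of the benzodioxine and the phthalide, which are known to survive these conditions.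

Step 11
Reactants: 17 methyl 5-[(6,7-dihydroxy-4-methyl-1-oxo-1,3-dihydro-2-benzofuran-5-yl)oxy]-2,2,7-trimethyl-4H-1,3-benzodioxine-6-carboxylate
Product: 18 methyl 2-[(6,7-dihydroxy-4-methyl-1-oxo-1,3-dihydro-2-benzofuran-5-yl)oxy]-4-hydroxy-3-(hydroxymethyl)-6-methylbenzoate (Compound NP-007516)
Conditions: AcOH/H2O/THF, 45 °C, under argon
Reagents that add atoms: none
Why: Mild aqueous acid hydrolysis of the ketal frees the phenol and the benzylic alcohol; an alcohol-free medium prevents benzylic ether formation, and the phthalide and the hindered methyl ester are stable.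

**Compound list**

1 | diethyl 2-(benzyloxy)malonate | CCOC(=O)C(OCc1ccccc1)C(=O)OCC | starting material
2 | 2-(benzyloxy)malonic acid | OC(=O)C(OCc1ccccc1)C(O)=O | intermediate
3 | bis(2,4,6-trichlorophenyl) 2-(benzyloxy)malonate | O=C(Oc1c(Cl)cc(Cl)cc1Cl)C(OCc1ccccc1)C(=O)Oc1c(Cl)cc(Cl)cc1Cl | intermediate
4 | tetronic acid (4-hydroxyfuran-2(5H)-one) | OC1=CC(=O)OC1 | starting material
5 | C-acylated tetronic acid: 2,4,6-trichlorophenyl 2-(benzyloxy)-3-(4-hydroxy-2-oxo-2,5-dihydrofuran-3-yl)-3-oxopropanoate (racemic, configurationally labile, not isolated) | O=C(Oc1c(Cl)cc(Cl)cc1Cl)C(OCc1ccccc1)C(=O)C1=C(O)COC1=O | intermediate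
6 | 3-(benzyloxy)-4-hydroxy-7H-furo[3,4-b]pyran-2,5-dione | O=C1OC2=C(C(=O)OC2)C(O)=C1OCc1ccccc1 | intermediate
7 | benzyl 3-(benzyloxy)-2,5-dioxo-5,7-dihydro-2H-furo[3,4-b]pyran-4-yl carbonate | O=C1OC2=C(C(=O)OC2)C(OC(=O)OCc2ccccc2)=C1OCc1ccccc1 | intermediate
8 | methyl orsellinate (methyl 2,4-dihydroxy-6-methylbenzoate) | COC(=O)c1c(C)cc(O)cc1O | starting material
9 | methyl 3-formyl-2,4-dihydroxy-6-methylbenzoate | COC(=O)c1c(C)cc(O)c(C=O)c1O | intermediate
10 | methyl 2,4-dihydroxy-3-(hydroxymethyl)-6-methylbenzoate | COC(=O)c1c(C)cc(O)c(CO)c1O | intermediate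
11 | methyl 5-hydroxy-2,2,7-trimethyl-4H-1,3-benzodioxine-6-carboxylate | COC(=O)c1c(C)cc2OC(C)(C)OCc2c1O | intermediate
12 | 1,1-dibromoprop-1-ene | CC=C(Br)Br | starting material
13 | bromo enol ether: methyl 5-{[(1Z)-1-bromoprop-1-en-1-yl]oxy}-2,2,7-trimethyl-4H-1,3-benzodioxine-6-carboxylate (not isolated) | C/C=C(\Br)Oc1c(C(=O)OC)c(C)cc2OC(C)(C)OCc12 | intermediate
14 | methyl 2,2,7-trimethyl-5-(prop-1-yn-1-yloxy)-4H-1,3-benzodioxine-6-carboxylate | CC#COc1c(C(=O)OC)c(C)cc2OC(C)(C)OCc12 | intermediate
15 | bridged lactone adduct: 2-oxabicyclo[2.2.2]octa-5,7-dien-3-one in which C3 of 7 is bonded to the aryloxy carbon and C7a of 7 to the methyl carbon of the former alkyne, butenolide still fused (racemic, one enantiomer drawn, not isolated) | O=C1O[C@@]23COC(=O)C2=C(OC(=O)OCc2ccccc2)[C@]1(OCc1ccccc1)C(Oc4c(C(=O)OC)c(C)cc5OC(C)(C)OCc45)=C3C | intermediate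
16 | methyl 5-{[6-(benzyloxy)-7-{[(benzyloxy)carbonyl]oxy}-4-methyl-1-oxo-1,3-dihydro-2-benzofuran-5-yl]oxy}-2,2,7-trimethyl-4H-1,3-benzodioxine-6-carboxylate | COC(=O)c1c(C)cc2OC(C)(C)OCc2c1Oc1c(C)c2COC(=O)c2c(OC(=O)OCc2ccccc2)c1OCc1ccccc1 | intermediate
17 | methyl 5-[(6,7-dihydroxy-4-methyl-1-oxo-1,3-dihydro-2-benzofuran-5-yl)oxy]-2,2,7-trimethyl-4H-1,3-benzodioxine-6-carboxylate | COC(=O)c1c(C)cc2OC(C)(C)OCc2c1Oc1c(C)c2COC(=O)c2c(O)c1O | intermediate
18 | methyl 2-[(6,7-dihydroxy-4-methyl-1-oxo-1,3-dihydro-2-benzofuran-5-yl)oxy]-4-hydroxy-3-(hydroxymethyl)-6-methylbenzoate (Compound NP-007516, achiral) | COC(=O)c1c(C)cc(O)c(CO)c1Oc1c(C)c2c(c(O)c1O)C(=O)OC2 | target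

**Step count**

Total steps: 11. Longest linear sequence: 7 steps (steps 5–11 from methyl orsellinate 8; the pyranone branch, steps 1–4 followed by 9–11, is equally long).

**Steps most likely to fail**

1. Step 9. The cycloaddition may be too slow, because the 3-benzyloxy group still donates into the diene and C7a is fully substituted. Prolonged heating would then let the ynol ether hydrate or oligomerise before it adds, or a competing orientation would erode the regiochemistry. Fallback (from 6 and 14, back to the route at 17): the diene is redesigned with a far stronger acceptor on O4. Compound 6 is treated with Tf2O and Et3N (CH2Cl2, −78 °C) to give 3-(benzyloxy)-2,5-dioxo-5,7-dihydro-2H-furo[3,4-b]pyran-4-yl trifluoromethanesulfonate F1. Heating F1 with 14 should give, through the corresponding bridged lactone adduct F2 and loss of CO2, the C7 aryl triflate of the diaryl ether F3. S–O cleavage of the triflate with Et4NOH in dioxane (the lactone re-closes on acidification) gives the C7 phenol F4. Hydrogenolysis of its single benzyl ether (H2, Pd/C) rejoins the route at 17.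

2. Step 8. The CuI coupling may stall, because the phenoxide of 11 is flanked on both sides and chelated to the ester. A second risk is that the bromo enol ether is substituted a second time to a ketene acetal before elimination. Fallback (from 11, back at 14): addition of the phenoxide to dichloroacetylene generated in the flask (trichloroethylene, K2CO3, DMF, 70 °C) should give the (E)-1,2-dichlorovinyl ether F5. n-BuLi (2.2 equiv, THF, −78 °C) eliminates HCl to the chloroethynyl ether F6 and exchanges its chlorine to give the lithium aryloxyacetylide F7. F7 is methylated with MeI (DMPU) to give 14. The di-ortho-substituted methyl benzoate should survive, because vinylic deprotonation and chlorine–lithium exchange are much faster at −78 °C than addition to this hindered ester.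

3. Step 3. Tetronic acid may self-condense or decompose at the temperature needed to activate the aryl malonate, so that acylation at C3 is outrun. Fallback (from 1 and 4, back at 6): a stepwise, low-temperature assembly. Mono-saponification of 1 (KOH, 1 equiv, EtOH, rt) gives ethyl hydrogen 2-(benzyloxy)malonate F8. DCC/DMAP coupling of F8 with tetronic acid 4 (Steglich-type O-acylation, then DMAP-mediated acyl shift to C3) gives the 3-acyltetronic acid F9. Heating F9 with catalytic TsOH in toluene closes the pyranone by lactonisation with loss of ethanol, giving 6.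

**Further compounds**

F1 | step 9 | 3-(benzyloxy)-2,5-dioxo-5,7-dihydro-2H-furo[3,4-b]pyran-4-yl trifluoromethanesulfonate | O=C1OC2=C(C(=O)OC2)C(OS(=O)(=O)C(F)(F)F)=C1OCc1ccccc1
F2 | step 9 | bridged lactone adduct of F1 and 14 (2-oxabicyclo[2.2.2]octa-5,7-dien-3-one, racemic, one enantiomer drawn, not isolated) | O=C1O[C@@]23COC(=O)C2=C(OS(=O)(=O)C(F)(F)F)[C@]1(OCc1ccccc1)C(Oc4c(C(=O)OC)c(C)cc5OC(C)(C)OCc45)=C3C
F3 | step 9 | methyl 5-{[6-(benzyloxy)-4-methyl-1-oxo-7-{[(trifluoromethyl)sulfonyl]oxy}-1,3-dihydro-2-benzofuran-5-yl]oxy}-2,2,7-trimethyl-4H-1,3-benzodioxine-6-carboxylate | COC(=O)c1c(C)cc2OC(C)(C)OCc2c1Oc1c(C)c2COC(=O)c2c(OS(=O)(=O)C(F)(F)F)c1OCc1ccccc1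
F4 | step 9 | methyl 5-{[6-(benzyloxy)-7-hydroxy-4-methyl-1-oxo-1,3-dihydro-2-benzofuran-5-yl]oxy}-2,2,7-trimethyl-4H-1,3-benzodioxine-6-carboxylate | COC(=O)c1c(C)cc2OC(C)(C)OCc2c1Oc1c(C)c2COC(=O)c2c(O)c1OCc1ccccc1
F5 | step 8 | methyl 5-{[(E)-1,2-dichloroethenyl]oxy}-2,2,7-trimethyl-4H-1,3-benzodioxine-6-carboxylate | Cl/C=C(/Cl)Oc1c(C(=O)OC)c(C)cc2OC(C)(C)OCc12
F6 | step 8 | methyl 5-[(chloroethynyl)oxy]-2,2,7-trimethyl-4H-1,3-benzodioxine-6-carboxylate (not isolated) | ClC#COc1c(C(=O)OC)c(C)cc2OC(C)(C)OCc12
F7 | step 8 | lithium aryloxyacetylide: methyl 5-[(lithioethynyl)oxy]-2,2,7-trimethyl-4H-1,3-benzodioxine-6-carboxylate (not isolated) | [Li]C#COc1c(C(=O)OC)c(C)cc2OC(C)(C)OCc12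
F8 | step 3 | ethyl hydrogen 2-(benzyloxy)malonate (racemic) | CCOC(=O)C(OCc1ccccc1)C(=O)O
F9 | step 3 | ethyl 2-(benzyloxy)-3-(4-hydroxy-2-oxo-2,5-dihydrofuran-3-yl)-3-oxopropanoate (racemic, configurationally labile) | CCOC(=O)C(OCc1ccccc1)C(=O)C1=C(O)COC1=O
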